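## Analysis of the target

The target, as drawn, consists of three oxygen heterocycles joined through aryl–C(sp3) bonds. Ring A is a 6-hydroxy-2-(4-hydroxyphenyl)-2,3-dihydrobenzofuran. Ring B is a 7-hydroxy-2-(4-hydroxyphenyl)-3-(3,5-dihydroxyphenyl)-2,3-dihydrobenzofuran bonded through its C5 to C3 of ring A. A tetra-aryl oxolane is bonded through its C3 to C4 of ring A. There are eight stereocentres in three blocks: ring A is 2S,3S and ring B is 2R,3R (both 2,3-trans), and the oxolane is 2R,3S,4R,5S, that is 2,3-trans, 3,4-cis and 4,5-trans, so the two bulkiest groups sit on one face. All four O-benzylic carbons carry a 4-oxygenated phenyl group and ionise readily under acid, which threatens epimerisation and Friedel–Crafts capture by the resorcinol rings; the ten phenols are oxidation-prone and are carried as methyl ethers to the last step. The difficulty lies in the congestion around C3a/C4 of ring A, in the contra-steric 3,4-cis pair of the oxolane, and in setting three stereochemical blocks in the right absolute sense without relay between them. The plan rests on one feature: oxolane C4–C5, with its 3,5-dihydroxyphenyl and 4-hydroxyphenyl groups, is an intact stilbene C=C unit, while O1–C2–C3 has the atoms of the enolate of a 4-hydroxyphenyl ketone whose α-carbon (C3) is bonded to C4 of ring A. The oxolane can therefore be assembled at the dihydrofuran oxidation level from a metal carbene at C3 and a stilbene.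

## Retrosynthetic reasoning

**24 to 23.** The ten aryl O–H bonds of 24 are traced back to the methyl ethers of 23. Methyl ethers are chosen because the building blocks 17 and 20 are bought in this form and because they survive carbene, radical and palladium chemistry. The forward step must cleave ten ethers without opening the three O-benzylic rings.

**23 to 22 to 21.** The C2–H and C3–H bonds of the oxolane are removed to give the cyclic enol ether 21 (C2=C3), since C2 and C3 are the only oxolane centres outside the stilbene unit. Forward, a proton must enter at C3 on the face away from the C4 aryl group, which gives the 3,4-cis pair, and hydride then reduces the oxocarbenium ion at C2. Hydride is expected to enter anti to the C3 substituent and give the 2-epimer 22, so a separate acid equilibration of the ionisable C2 centre leads to 23.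

**21 to 19 and 20.** Cutting C3–C4 and O1–C5 of 21 gives diazo ketone 19 and stilbene 20. This cut removes one ring, two skeletal bonds and two stereocentres at once, and one partner is commercial. The polarity fits: the carbene carbon is electrophilic, and the carbon of 20 bearing the 4-methoxyphenyl group is the one best able to carry positive charge. The forward reaction has to join a crowded carbene with a 1,2-disubstituted alkene, select the alkene face through the catalyst and finish by O- rather than C-closure.

**19 to 18 to 16 and 17.** The diazo group is traced to the methylene of ketone 18 (diazo transfer). The aryl C4–CH2 bond of 18 is then cut to triflate 16 and methyl ketone 17 (ketone α-arylation). This places the hindered aryl–carbon bond formation on a robust cross-coupling and keeps the phenol-derived handle of ring A for exactly this purpose.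

**16 to 5 and 15.** The bond between C3 of ring A and C5 of ring B is cut to acid 5 and aryl bromide 15. It separates two independently made enantiopure halves, and the C3 carboxyl group is what the ring contraction delivers. Forward, the C3 radical formed by decarboxylation must be arylated anti to the C2 aryl group, and the aryl bromide must react in preference to the triflate.

**5 to 4 to 3 to 2 to 1.** The C3–C3a bond of ring A is traced to the C4–C4a bond of flavanone 3 (oxidative ring contraction), which comes from 1 by methylation of the two free phenols and sulfonylation of the chelated one. The C2 stereocentre of ring A is thus taken from the chiral pool.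

**15 to 14 to 13 to 12 to 11 to 10 to 8 and 9, and 8 to 6 and 7.** The C2–C3 bond of ring B is cut to a diaryl carbene at C3 and a benzylic C–H bond of the 4-methoxybenzyl ether in 13. An enantioselective C–H insertion sets C3 and gives the cis isomer 14, and acid turns C2 over to the trans isomer 15. The carbene precursor 13 comes from hydrazone 12, ketone 11 and carbinol 10. Carbinol 10 is assembled from aldehyde 8 and organomagnesium reagent 9, and 8 from phenol 6 and benzylic chloride 7.

## Alternatives that were turned down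

**Alternative 1:** The disconnection is at the two aryl–carbon bonds on C3a and C4 of the benzene ring of ring A, so that this ring enters as an aryne. In the forward key step, fluoride releases the aryne from silyl triflate A3. The enolate carbon of β-ketoester A2, which carries ring B, adds to it; the aryl anion closes on the ketone and the four-membered alkoxide fragments to arylacetate A1. In A1 the aroyl carbon is the future C3 of ring A and the CH2 group the future oxolane C3.
- For: it builds the crowded 1,2,3,5-tetrasubstituted arene with both carbon substituents in one metal-free step, and the regiochemistry is guided by the methoxy group next to the aryl anion. On convergence at this ring it is stronger than the chosen route, which needs a radical arylation at a hindered C3.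
- Against: it sets no stereocentre. From A1 the furan ring A must still be closed, which needs cleavage of a flanked methyl ether, introduction of C2 with its aryl group and control of the trans pair in the correct absolute sense relative to ring B. The ester must also be turned into the aryl ketone, and the oxolane is untouched.
- Comparison: the chosen route takes both stereocentres of ring A from 1 in four steps and concentrates its risk in a single bond-forming event.

**Alternative 2:** The disconnection is at C3–C3a of ring A, traced to the C4–C4a bond of flavanone A5. In the forward key step, a trivalent iodine oxidant in an orthoformate medium iodinates C3 of the enol ether; the aryl carbon C4a migrates from C4 to C3 and C4 is expelled as the methyl ester, giving A4.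
- For: chiral-pool origin of C2, a trans ester by mechanism and by thermodynamics, and a triflate placed for later coupling.
- Against: as the strategy-defining step it delivers only ring A with a carboxyl group. It gives no answer to the oxolane, which holds four of the eight stereocentres, nor to the replacement of the carboxyl group by ring B. A shift of the 2-aryl group competes.
- Comparison: A5 is the same compound as 3 and A4 the same as 4; the chosen route uses this very transformation as a supporting step (step 3). On ring A the two are equal, and the chosen strategy adds the construction of the oxolane.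

**Alternative 3:** The disconnection is at oxolane C2–C3 and C4–C5. In the forward key step, thermal conrotatory opening of trans-oxirane A7 gives a W-shaped carbonyl ylide, which adds suprafacially across the Z-alkene A8 on C4 of ring A. The product is A6, the same compound as 23.
- For: the saturated oxolane forms directly with all four stereocentres, the 2,5-cis relationship coming from the ylide shape and the 3,4-cis pair from the Z-alkene. No enol ether reduction or epimerisation is needed, so in step economy of the endgame it is stronger than the chosen route.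
- Against: an oxirane with two plain aryl groups opens only under forcing thermal or electron-transfer conditions. The ylide is electron-rich and A8 is an unactivated, hindered, electron-rich dipolarophile, so the frontier orbitals are poorly matched. A8 can isomerise to the E-alkene, and there is no handle for the face of A8 or for exo/endo control, so diastereomer mixtures are expected. A8 also needs its own Z-selective synthesis at a hindered position.
- Comparison: the chosen route pairs an electrophilic carbene with an electron-rich alkene, takes the absolute configuration from a catalyst and uses commercial 20 unchanged, at the price of two later stereochemical adjustments.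

Key step: step 14

Assumption: the antipode of the chiral dirhodium catalyst named in step 9 is taken to be the one that gives the drawn configuration; if the sense of induction is the reverse, the mirror-image catalyst is used in that step.

Shorthand in names: B-yl = (2R,3R)-3-(3,5-dimethoxyphenyl)-7-methoxy-2-(4-methoxyphenyl)-2,3-dihydro-1-benzofuran-5-yl (ring B, bonded through C5).

## Route

Step 1
Reactants: 1 (2S)-naringenin
Product: 2 (2S)-5-hydroxy-7-methoxy-2-(4-methoxyphenyl)-2,3-dihydro-4H-1-benzopyran-4-one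
Conditions: TMSCHN2, i-Pr2NEt, MeOH–MeCN, 0 °C → rt
Reagents that add atoms: trimethylsilyldiazomethane, C[Si](C)(C)C=[N+]=[N-]
Why: Diazoalkane O-methylation touches only the two free acidic phenols (7-OH, 4'-OH), the 5-OH being tied up in a hydrogen bond to C4=O; no strong base is present, so the flavanone should not open to the chalcone and C2 stays S.

Step 2
Reactants: 2 (2S)-5-hydroxy-7-methoxy-2-(4-methoxyphenyl)-2,3-dihydro-4H-1-benzopyran-4-one
Product: 3 (2S)-7-methoxy-2-(4-methoxyphenyl)-4-oxo-3,4-dihydro-2H-1-benzopyran-5-yl trifluoromethanesulfonate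
Conditions: Tf2O, pyridine, CH2Cl2, 0 °C
Reagents that add atoms: trifluoromethanesulfonic anhydride, O=S(=O)(OS(=O)(=O)C(F)(F)F)C(F)(F)F
Why: O-sulfonylation of the remaining chelated phenol installs the later cross-coupling handle and lowers the electron density of the arene before the oxidative step.

Step 3
Reactants: 3 (2S)-7-methoxy-2-(4-methoxyphenyl)-4-oxo-3,4-dihydro-2H-1-benzopyran-5-yl trifluoromethanesulfonate
Product: 4 methyl (2S,3S)-6-methoxy-2-(4-methoxyphenyl)-4-[(trifluoromethanesulfonyl)oxy]-2,3-dihydro-1-benzofuran-3-carboxylate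
Conditions: PhI(OAc)2, HC(OMe)3, H2SO4 (cat.), rt
Reagents that add atoms: trimethyl orthoformate, COC(OC)OC
Why: Oxidative ring contraction of a flavanone by trivalent iodine: the ketal-derived enol ether is iodinated at C3 anti to the 2-aryl group, aryl carbon C4a migrates from C4 to C3 with loss of iodobenzene, and the dimethoxycarbenium terminus becomes the methyl ester; C2 takes no part and keeps its configuration, and the ester ends trans to the aryl group (3S), which is also the thermodynamic arrangement.

Step 4
Reactants: 4 methyl (2S,3S)-6-methoxy-2-(4-methoxyphenyl)-4-[(trifluoromethanesulfonyl)oxy]-2,3-dihydro-1-benzofuran-3-carboxylate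
Product: 5 (2S,3S)-6-methoxy-2-(4-methoxyphenyl)-4-[(trifluoromethanesulfonyl)oxy]-2,3-dihydro-1-benzofuran-3-carboxylic acid
Conditions: Me3SnOH, ClCH2CH2Cl, 80 °C; aq. HCl wash
Reagents that add atoms: trimethyltin hydroxide, C[Sn](C)(C)O
Why: Trimethyltin hydroxide cleaves the methyl ester under nearly neutral conditions and spares the aryl triflate; the configuration at C3 is of no consequence beyond this point because C3 becomes a radical in step 11.

Step 5
Reactants: 6 5-bromo-2-hydroxy-3-methoxybenzaldehyde; 7 4-methoxybenzyl chloride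
Product: 8 5-bromo-3-methoxy-2-[(4-methoxyphenyl)methoxy]benzaldehyde
Conditions: K2CO3, DMF, 60 °C
Reagents that add atoms: none
Why: Williamson ether synthesis on the phenol; the 4-methoxybenzyl group is not a protecting group here but the future C2 of ring B with its aryl substituent.

Step 6
Reactants: 8 5-bromo-3-methoxy-2-[(4-methoxyphenyl)methoxy]benzaldehyde; 9 3,5-dimethoxyphenylmagnesium chloride
Product: 10 (RS)-{5-bromo-3-methoxy-2-[(4-methoxyphenyl)methoxy]phenyl}(3,5-dimethoxyphenyl)methanol
Conditions: THF, −40 → 0 °C; aq. NH4Cl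
Reagents that add atoms: none
Why: Grignard addition to the aldehyde, which at low temperature is much faster than magnesium–bromine exchange at the aryl bromide; the carbinol centre is racemic and is erased in step 7.

Step 7
Reactants: 10 (RS)-{5-bromo-3-methoxy-2-[(4-methoxyphenyl)methoxy]phenyl}(3,5-dimethoxyphenyl)methanol
Product: 11 {5-bromo-3-methoxy-2-[(4-methoxyphenyl)methoxy]phenyl}(3,5-dimethoxyphenyl)methanone
Conditions: MnO2, CH2Cl2, rt
Reagents that add atoms: none
Why: Oxidation of a doubly benzylic alcohol with MnO2, which leaves the benzyl ether and the aryl bromide alone.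

Step 8
Reactants: 11 {5-bromo-3-methoxy-2-[(4-methoxyphenyl)methoxy]phenyl}(3,5-dimethoxyphenyl)methanone
Product: 12 hydrazone of 11 (E/Z mixture)
Conditions: N2H4·H2O (excess), AcOH (cat.), EtOH, 80 °C
Reagents that add atoms: hydrazine (as hydrate), NN
Why: Condensation of a diaryl ketone with excess hydrazine, the excess suppressing azine formation; the C=N geometry is irrelevant because both isomers give the same diazo compound.

Step 9
Reactants: 12 hydrazone of 11 (E/Z mixture)
Product: 14 (2S,3R)-5-bromo-3-(3,5-dimethoxyphenyl)-7-methoxy-2-(4-methoxyphenyl)-2,3-dihydro-1-benzofuran (2,3-cis), via diaryldiazomethane 13 (not isolated)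
Conditions: MnO2, CH2Cl2, 0 °C; filter; Rh2(R-PTAD)4 (1 mol%), CH2Cl2, 0 °C → rt
Reagents that add atoms: none
Why: Dehydrogenation of the hydrazone gives the donor/donor diazo compound, and the dirhodium carbene inserts into the activated benzylic C–H bond of the 4-methoxybenzyl ether in a 1,5-fashion, a known enantioselective route to cis-2,3-diaryl-2,3-dihydrobenzofurans; the chiral carboxylate sets C3 (R) and the insertion delivers the cis isomer, of which only C3 needs to be correct.

Step 10
Reactants: 14 (2S,3R)-5-bromo-3-(3,5-dimethoxyphenyl)-7-methoxy-2-(4-methoxyphenyl)-2,3-dihydro-1-benzofuran (2,3-cis)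
Product: 15 (2R,3R)-5-bromo-3-(3,5-dimethoxyphenyl)-7-methoxy-2-(4-methoxyphenyl)-2,3-dihydro-1-benzofuran (2,3-trans)
Conditions: CF3CO2H, CH2Cl2, 0 °C → rt
Reagents that add atoms: none
Why: Acid-mediated epimerisation of a 2-(4-alkoxyphenyl)-2,3-dihydrobenzofuran: the C2–O bond ionises to a 4-methoxybenzylic cation and a phenol, and reclosure gives the thermodynamically favoured trans isomer (2R); C3 cannot ionise and stays R.

Step 11
Reactants: 5 (2S,3S)-6-methoxy-2-(4-methoxyphenyl)-4-[(trifluoromethanesulfonyl)oxy]-2,3-dihydro-1-benzofuran-3-carboxylic acid; 15 (2R,3R)-5-bromo-3-(3,5-dimethoxyphenyl)-7-methoxy-2-(4-methoxyphenyl)-2,3-dihydro-1-benzofuran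
Product: 16 (2S,3S)-3-(B-yl)-6-methoxy-2-(4-methoxyphenyl)-2,3-dihydro-1-benzofuran-4-yl trifluoromethanesulfonate
Conditions: Ir[dF(CF3)ppy]2(dtbbpy)PF6 (2 mol%), NiCl2·glyme (10 mol%), dtbbpy (15 mol%), Cs2CO3, DMF, blue LEDs, rt
Reagents that add atoms: none
Why: Photoredox–nickel decarboxylative arylation: the carboxylate is oxidised by the excited iridium complex, loses CO2 and gives a secondary benzylic radical at C3, which is captured by the aryl–nickel species formed by oxidative addition into the C–Br bond of 15 (faster with bipyridine–nickel than insertion into the hindered C–OTf bond); the new aryl group is delivered anti to the C2 aryl group, which gives the trans isomer (3S), and C2 is untouched.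

Step 12
Reactants: 16 (2S,3S)-3-(B-yl)-6-methoxy-2-(4-methoxyphenyl)-2,3-dihydro-1-benzofuran-4-yl trifluoromethanesulfonate; 17 1-(4-methoxyphenyl)ethan-1-one
Product: 18 2-[(2S,3S)-3-(B-yl)-6-methoxy-2-(4-methoxyphenyl)-2,3-dihydro-1-benzofuran-4-yl]-1-(4-methoxyphenyl)ethan-1-one
Conditions: Pd2(dba)3 (2.5 mol%), XPhos (10 mol%), K3PO4, toluene, 90 °C
Reagents that add atoms: none
Why: Palladium-catalysed α-arylation of a methyl ketone with an aryl triflate; the bulky biarylphosphine copes with the ortho substituent, the weak base spares the triflate, and a second arylation is held back by the hindered product enolate.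

Step 13
Reactants: 18 2-[(2S,3S)-3-(B-yl)-6-methoxy-2-(4-methoxyphenyl)-2,3-dihydro-1-benzofuran-4-yl]-1-(4-methoxyphenyl)ethan-1-one
Product: 19 2-diazo-2-[(2S,3S)-3-(B-yl)-6-methoxy-2-(4-methoxyphenyl)-2,3-dihydro-1-benzofuran-4-yl]-1-(4-methoxyphenyl)ethan-1-one
Conditions: p-ABSA, DBU, MeCN, 0 °C → rt
Reagents that add atoms: 4-acetamidobenzenesulfonyl azide, CC(=O)Nc1ccc(cc1)S(=O)(=O)N=[N+]=[N-]
Why: Regitz diazo transfer to a benzyl aryl ketone, whose methylene group is acidic enough for an amidine base; no stereocentre is affected, since the diarylmethine C3–H of ring A is far too weakly acidic.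

Step 14
Reactants: 19 2-diazo-2-[(2S,3S)-3-(B-yl)-6-methoxy-2-(4-methoxyphenyl)-2,3-dihydro-1-benzofuran-4-yl]-1-(4-methoxyphenyl)ethan-1-one; 20 (E)-1,3-dimethoxy-5-[2-(4-methoxyphenyl)ethenyl]benzene
Product: 21 (2S,3S)-3-(B-yl)-4-[(4S,5S)-4-(3,5-dimethoxyphenyl)-2,5-bis(4-methoxyphenyl)-4,5-dihydrofuran-3-yl]-6-methoxy-2-(4-methoxyphenyl)-2,3-dihydro-1-benzofuran
Conditions: Rh2(PTAD)4 (2 mol%, one antipode, chosen for the configuration of 21), 20 (5 equiv), CH2Cl2, slow addition of 19, rt → 40 °C
Reagents that add atoms: none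
Why: Proposed new method: Rh2(PTAD)4 converts 19 into an electrophilic donor/acceptor rhodium carbene, which is attacked by the alkene carbon of 20 bearing the 3,5-dimethoxyphenyl group, so that positive charge develops on the 4-methoxybenzylic carbon; the ketone oxygen of the resulting rhodium enolate then closes on that carbon and the catalyst is released, forming C3–C4 and O1–C5 (oxolane numbering) in one operation. If a cyclopropane closes first, it is a donor–acceptor cyclopropyl ketone of the constitution of F2, whose polarised bond reopens to the same zwitterion (Cloke–Wilson ring expansion). The closest known reaction types are the Rh2(PTAD)4-catalysed cyclopropanation of styrenes with α-aryl-α-diazo ketones and the formal (3+2) annulation of diazo carbonyl compounds with vinyl ethers to dihydrofurans; a trans-1,2-diaryl alkene as partner and a carbene as crowded as this one lie outside both. The ring closes by attack of the enolate oxygen on the benzylic cation, a 5-exo-trig closure when the cation is written in its quinoid form. C4 is set in the C–C bond-forming event, where the chiral dirhodium tetracarboxylate selects the alkene face without reliance on the remote centres of rings A and B, and C5 is set relative to C4 on ring closure, which places the two aryl groups trans as in the E-alkene. The step needs regioselectivity, secured by the far better cation stabilisation of the 4-methoxyphenyl than of the 3,5-dimethoxyphenyl group; chemoselectivity for the alkene over the electron-rich arenes of 19 itself, helped by slow addition of 19 to an excess of 20; and O- over C-closure, favoured by the stabilised cation and the aryl ketone.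

Step 15
Reactants: 21 (2S,3S)-3-(B-yl)-4-[(4S,5S)-4-(3,5-dimethoxyphenyl)-2,5-bis(4-methoxyphenyl)-4,5-dihydrofuran-3-yl]-6-methoxy-2-(4-methoxyphenyl)-2,3-dihydro-1-benzofuran
Product: 22 (2S,3S)-3-(B-yl)-4-[(2S,3S,4R,5S)-4-(3,5-dimethoxyphenyl)-2,5-bis(4-methoxyphenyl)oxolan-3-yl]-6-methoxy-2-(4-methoxyphenyl)-2,3-dihydro-1-benzofuran (2-epimer of 23)
Conditions: Et3SiH, CF3CO2H, CH2Cl2, −40 → 0 °C
Reagents that add atoms: none
Why: Ionic hydrogenation of a cyclic enol ether: the proton adds to C3 on the face opposite the C4 aryl group, which sets 3S and the 3,4-cis pair; the oxocarbenium ion at C2, stabilised by O1 and the 4-methoxyphenyl group, takes hydride from the silane on the face opposite the large C3 substituent (held pseudoaxial to avoid the coplanar C2 aryl group), which should give the 2,3-cis arrangement (2S). C4 and C5 are not touched, and low temperature with a limited amount of acid should keep the O-benzylic rings from ionising while silane is present.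

Step 16
Reactants: 22 (2S,3S)-3-(B-yl)-4-[(2S,3S,4R,5S)-4-(3,5-dimethoxyphenyl)-2,5-bis(4-methoxyphenyl)oxolan-3-yl]-6-methoxy-2-(4-methoxyphenyl)-2,3-dihydro-1-benzofuran
Product: 23 (2S,3S)-3-(B-yl)-4-[(2R,3S,4R,5S)-4-(3,5-dimethoxyphenyl)-2,5-bis(4-methoxyphenyl)oxolan-3-yl]-6-methoxy-2-(4-methoxyphenyl)-2,3-dihydro-1-benzofuran
Conditions: CF3CO2H, CH2Cl2, 0 °C → rt (no silane)
Reagents that add atoms: none
Why: Acid-catalysed epimerisation of a 2-aryl oxolane, known from tetrahydrofuran lignans: reversible ionisation of the 4-methoxybenzylic C2–O1 bond and reclosure should lead to the isomer with the C2 aryl group trans to the C3 substituent (2R); C3 and C4 cannot ionise and stay, while C5 and the C2 centres of rings A and B, which can, already hold their favoured trans arrangement.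

Step 17
Reactants: 23 decamethyl ether of the target
Product: 24 (2S,3S)-3-[(2R,3R)-3-(3,5-dihydroxyphenyl)-7-hydroxy-2-(4-hydroxyphenyl)-2,3-dihydro-1-benzofuran-5-yl]-4-[(2R,3S,4R,5S)-4-(3,5-dihydroxyphenyl)-2,5-bis(4-hydroxyphenyl)oxolan-3-yl]-2-(4-hydroxyphenyl)-2,3-dihydro-1-benzofuran-6-ol
Conditions: BBr3 (excess), CH2Cl2, −78 °C → rt; MeOH, H2O
Reagents that add atoms: none
Why: Lewis acid cleavage of aryl methyl ethers, the usual last step for permethylated oligostilbenes; bromide attacks the methyl groups of the boron-complexed ethers, and the low starting temperature is meant to keep the O-benzylic rings closed, all of which are already in their thermodynamically preferred configurations.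

## Compound list

1 | (2S)-naringenin, (2S)-5,7-dihydroxy-2-(4-hydroxyphenyl)-2,3-dihydro-4H-1-benzopyran-4-one | C1[C@H](Oc2cc(O)cc(O)c2C1=O)c1ccc(O)cc1 | starting material
2 | (2S)-5-hydroxy-7-methoxy-2-(4-methoxyphenyl)-2,3-dihydro-4H-1-benzopyran-4-one | C1[C@H](Oc2cc(OC)cc(O)c2C1=O)c1ccc(OC)cc1 | intermediate
3 | (2S)-7-methoxy-2-(4-methoxyphenyl)-4-oxo-3,4-dihydro-2H-1-benzopyran-5-yl trifluoromethanesulfonate | C1[C@H](Oc2cc(OC)cc(OS(=O)(=O)C(F)(F)F)c2C1=O)c1ccc(OC)cc1 | intermediate
4 | methyl (2S,3S)-6-methoxy-2-(4-methoxyphenyl)-4-[(trifluoromethanesulfonyl)oxy]-2,3-dihydro-1-benzofuran-3-carboxylate | COc1ccc([C@H]2Oc3cc(OC)cc(OS(=O)(=O)C(F)(F)F)c3[C@@H]2C(=O)OC)cc1 | intermediate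
5 | (2S,3S)-6-methoxy-2-(4-methoxyphenyl)-4-[(trifluoromethanesulfonyl)oxy]-2,3-dihydro-1-benzofuran-3-carboxylic acid | COc1ccc([C@H]2Oc3cc(OC)cc(OS(=O)(=O)C(F)(F)F)c3[C@@H]2C(=O)O)cc1 | intermediate
6 | 5-bromo-2-hydroxy-3-methoxybenzaldehyde | COc1cc(Br)cc(C=O)c1O | starting material
7 | 4-methoxybenzyl chloride | COc1ccc(CCl)cc1 | starting material
8 | 5-bromo-3-methoxy-2-[(4-methoxyphenyl)methoxy]benzaldehyde | COc1ccc(COc2c(OC)cc(Br)cc2C=O)cc1 | intermediate
9 | 3,5-dimethoxyphenylmagnesium chloride | COc1cc(OC)cc([Mg]Cl)c1 | starting material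
10 | (RS)-{5-bromo-3-methoxy-2-[(4-methoxyphenyl)methoxy]phenyl}(3,5-dimethoxyphenyl)methanol | COc1ccc(COc2c(OC)cc(Br)cc2C(O)c2cc(OC)cc(OC)c2)cc1 | intermediate
11 | {5-bromo-3-methoxy-2-[(4-methoxyphenyl)methoxy]phenyl}(3,5-dimethoxyphenyl)methanone | COc1ccc(COc2c(OC)cc(Br)cc2C(=O)c2cc(OC)cc(OC)c2)cc1 | intermediate
12 | hydrazone of 11 (E/Z mixture) | COc1ccc(COc2c(OC)cc(Br)cc2C(=NN)c2cc(OC)cc(OC)c2)cc1 | intermediate
13 | 5-bromo-1-[diazo(3,5-dimethoxyphenyl)methyl]-3-methoxy-2-[(4-methoxyphenyl)methoxy]benzene | COc1ccc(COc2c(OC)cc(Br)cc2C(=[N+]=[N-])c2cc(OC)cc(OC)c2)cc1 | intermediate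
14 | (2S,3R)-5-bromo-3-(3,5-dimethoxyphenyl)-7-methoxy-2-(4-methoxyphenyl)-2,3-dihydro-1-benzofuran (2,3-cis) | Brc1cc(OC)c2c(c1)[C@@H](c1cc(OC)cc(OC)c1)[C@@H](c1ccc(OC)cc1)O2 | intermediate
15 | (2R,3R)-5-bromo-3-(3,5-dimethoxyphenyl)-7-methoxy-2-(4-methoxyphenyl)-2,3-dihydro-1-benzofuran (2,3-trans) | Brc1cc(OC)c2c(c1)[C@@H](c1cc(OC)cc(OC)c1)[C@H](c1ccc(OC)cc1)O2 | intermediate
16 | (2S,3S)-3-[(2R,3R)-3-(3,5-dimethoxyphenyl)-7-methoxy-2-(4-methoxyphenyl)-2,3-dihydro-1-benzofuran-5-yl]-6-methoxy-2-(4-methoxyphenyl)-2,3-dihydro-1-benzofuran-4-yl trifluoromethanesulfonate | COc1ccc([C@H]2Oc3cc(OC)cc(OS(=O)(=O)C(F)(F)F)c3[C@@H]2c2cc(OC)c3c(c2)[C@@H](c2cc(OC)cc(OC)c2)[C@H](c2ccc(OC)cc2)O3)cc1 | intermediate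
17 | 1-(4-methoxyphenyl)ethan-1-one | COc1ccc(C(C)=O)cc1 | starting material
18 | 2-{(2S,3S)-3-[(2R,3R)-3-(3,5-dimethoxyphenyl)-7-methoxy-2-(4-methoxyphenyl)-2,3-dihydro-1-benzofuran-5-yl]-6-methoxy-2-(4-methoxyphenyl)-2,3-dihydro-1-benzofuran-4-yl}-1-(4-methoxyphenyl)ethan-1-one | COc1ccc([C@H]2Oc3cc(OC)cc(CC(=O)c4ccc(OC)cc4)c3[C@@H]2c2cc(OC)c3c(c2)[C@@H](c2cc(OC)cc(OC)c2)[C@H](c2ccc(OC)cc2)O3)cc1 | intermediate
19 | 2-diazo-2-{(2S,3S)-3-[(2R,3R)-3-(3,5-dimethoxyphenyl)-7-methoxy-2-(4-methoxyphenyl)-2,3-dihydro-1-benzofuran-5-yl]-6-methoxy-2-(4-methoxyphenyl)-2,3-dihydro-1-benzofuran-4-yl}-1-(4-methoxyphenyl)ethan-1-one | COc1ccc([C@H]2Oc3cc(OC)cc(C(=[N+]=[N-])C(=O)c4ccc(OC)cc4)c3[C@@H]2c2cc(OC)c3c(c2)[C@@H](c2cc(OC)cc(OC)c2)[C@H](c2ccc(OC)cc2)O3)cc1 | intermediate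
20 | (E)-1,3-dimethoxy-5-[2-(4-methoxyphenyl)ethenyl]benzene | COc1ccc(/C=C/c2cc(OC)cc(OC)c2)cc1 | starting material
21 | (2S,3S)-3-[(2R,3R)-3-(3,5-dimethoxyphenyl)-7-methoxy-2-(4-methoxyphenyl)-2,3-dihydro-1-benzofuran-5-yl]-4-[(4S,5S)-4-(3,5-dimethoxyphenyl)-2,5-bis(4-methoxyphenyl)-4,5-dihydrofuran-3-yl]-6-methoxy-2-(4-methoxyphenyl)-2,3-dihydro-1-benzofuran | COc1ccc([C@H]2Oc3cc(OC)cc(C4=C(c5ccc(OC)cc5)O[C@H](c5ccc(OC)cc5)[C@H]4c4cc(OC)cc(OC)c4)c3[C@@H]2c2cc(OC)c3c(c2)[C@@H](c2cc(OC)cc(OC)c2)[C@H](c2ccc(OC)cc2)O3)cc1 | intermediate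
22 | (2S,3S)-3-[(2R,3R)-3-(3,5-dimethoxyphenyl)-7-methoxy-2-(4-methoxyphenyl)-2,3-dihydro-1-benzofuran-5-yl]-4-[(2S,3S,4R,5S)-4-(3,5-dimethoxyphenyl)-2,5-bis(4-methoxyphenyl)oxolan-3-yl]-6-methoxy-2-(4-methoxyphenyl)-2,3-dihydro-1-benzofuran | COc1ccc([C@H]2Oc3cc(OC)cc([C@@H]4[C@H](c5cc(OC)cc(OC)c5)[C@@H](c5ccc(OC)cc5)O[C@@H]4c4ccc(OC)cc4)c3[C@@H]2c2cc(OC)c3c(c2)[C@@H](c2cc(OC)cc(OC)c2)[C@H](c2ccc(OC)cc2)O3)cc1 | intermediate
23 | (2S,3S)-3-[(2R,3R)-3-(3,5-dimethoxyphenyl)-7-methoxy-2-(4-methoxyphenyl)-2,3-dihydro-1-benzofuran-5-yl]-4-[(2R,3S,4R,5S)-4-(3,5-dimethoxyphenyl)-2,5-bis(4-methoxyphenyl)oxolan-3-yl]-6-methoxy-2-(4-methoxyphenyl)-2,3-dihydro-1-benzofuran | COc1ccc([C@H]2Oc3cc(OC)cc([C@@H]4[C@H](c5cc(OC)cc(OC)c5)[C@@H](c5ccc(OC)cc5)O[C@H]4c4ccc(OC)cc4)c3[C@@H]2c2cc(OC)c3c(c2)[C@@H](c2cc(OC)cc(OC)c2)[C@H](c2ccc(OC)cc2)O3)cc1 | intermediate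
24 | (2S,3S)-3-[(2R,3R)-3-(3,5-dihydroxyphenyl)-7-hydroxy-2-(4-hydroxyphenyl)-2,3-dihydro-1-benzofuran-5-yl]-4-[(2R,3S,4R,5S)-4-(3,5-dihydroxyphenyl)-2,5-bis(4-hydroxyphenyl)oxolan-3-yl]-2-(4-hydroxyphenyl)-2,3-dihydro-1-benzofuran-6-ol | Oc1ccc([C@H]2Oc3cc(O)cc([C@@H]4[C@H](c5cc(O)cc(O)c5)[C@@H](c5ccc(O)cc5)O[C@H]4c4ccc(O)cc4)c3[C@@H]2c2cc(O)c3c(c2)[C@@H](c2cc(O)cc(O)c2)[C@H](c2ccc(O)cc2)O3)cc1 | target

## Step count and least certain steps

Total step count: 17. Longest linear sequence: 13 steps (steps 5 to 17, from 6); the branch from 1 is 11 steps (steps 1 to 4 and 11 to 17).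

**Step 14 (key step, proposed new method).** The trans-1,2-diaryl alkene may intercept the crowded carbene too slowly. The carbene would then be consumed by attack on its own electron-rich arenes (a six-membered closure onto the benzene ring of ring B is geometrically possible) or by dimerisation. Incomplete face selection at the alkene and a cyclopropane that does not ring-expand are further possibilities. The fallback uses known chemistry and runs from 18 back to 21:
- Knoevenagel-type condensation of 18 with 3,5-dimethoxybenzaldehyde (piperidine, AcOH, toluene, reflux with removal of water) should give the α-aryl chalcone F1.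
- Corey–Chaykovsky cyclopropanation of F1 with the ylide from (4-methoxybenzyl)dimethylsulfonium tetrafluoroborate and Cs2CO3 in MeCN should give the donor–acceptor cyclopropyl ketone F2. The benzylic ylide carbon adds to the carbon bearing the 3,5-dimethoxyphenyl group and the enolate closes the three-membered ring.
- Cloke–Wilson ring expansion of F2 with Sc(OTf)3 in CH2Cl2, or on heating, opens the bond between the acyl-bearing carbon and the 4-methoxyphenyl-bearing carbon and closes the enolate oxygen on the latter, giving 21 with the 4,5-trans arrangement.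
- The configuration at C4 is then under substrate control or under the control of a sulfonium salt made from a chiral sulfide, and the two 4,5-trans diastereomers are separated.

**Step 11.** Capture of the hindered C3 radical by nickel may be slow. The radical would then dimerise, abstract hydrogen, or be oxidised further with loss of the C2 proton and aromatisation of ring A; insertion of nickel into the C–OTf bond is a second competing process. The fallback runs from 5 and 15 to 16 and reverses the polarity of the aryl partner: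
- Acid 5 is converted with N-hydroxyphthalimide, N,N'-diisopropylcarbodiimide and DMAP into the N-hydroxyphthalimide ester F3.
- Bromide 15 is converted with n-BuLi at −78 °C into the aryllithium F4 and with ZnCl2 into the arylzinc chloride F5.
- F3 and F5 are coupled with NiCl2·glyme and dtbbpy in THF–DMF at rt, a decarboxylative Negishi-type arylation of a redox-active ester, to give 16 with the same anti delivery of the aryl group.

**Step 3.** Migration of the 4-methoxyphenyl group from C2 to C3 (leading to an isoflavone) or simple dehydrogenation may compete with migration of the ring carbon, because the 2-aryl group is electron-rich. Acid-induced ring opening would erode the configuration at C2. The fallback runs from 3 to 4 by a Wolff ring contraction, in which only the carbon attached to the carbonyl group can migrate: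
- Enolisation of 3 with LiHMDS at −78 °C and acylation with 2,2,2-trifluoroethyl trifluoroacetate gives the 3-trifluoroacetyl flavanone F6.
- Detrifluoroacetylative diazo transfer (MsN3, Et3N, MeCN, water) gives the 3-diazo flavanone F7.
- Irradiation in methanol gives, through the ketene F8, the cis ester F9, formed by protonation anti to the 2-aryl group.
- NaOMe in MeOH equilibrates F9 to the trans ester 4.
- The enolate must be kept cold to avoid ring opening to the chalcone.

**Step 15.** Once any O-benzylic C–O bond ionises in the presence of silane, it is cleaved reductively and irreversibly. Reversible protonation of the enol ether could also erode the kinetic 3,4-cis selectivity. The fallback runs from 21 to 23, bypasses 22 and step 16, and keeps hydride and benzylic cations apart: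
- Hydration of 21 with dilute HCl in THF gives the hydroxy ketone F10 (in equilibrium with its lactol), C3 again being set by protonation anti to the C4 aryl group.
- NaBH4 in MeOH–THF gives the 1,4-diol F11.
- Acid-catalysed cyclodehydration (TsOH cat., CH2Cl2) closes the oxolane through the 4-methoxybenzylic cation under thermodynamic control to give 23.
- The α-centre of F10 must not be left under acid for long.

**Step 16.** The ring-opened 4-methoxybenzylic cation may be captured irreversibly by a neighbouring dimethoxyphenyl ring (Friedel–Crafts closure to an indane) before the hydroxyl group recloses. The equilibrium may also fail to favour the 2,3-trans isomer strongly enough. The fallback runs from 22 to 24 with the order of the last two operations reversed: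
- Demethylation of 22 with BBr3 in CH2Cl2 gives the 2-epimer of the target, F12.
- Epimerisation at C2 is then carried out on the free phenol with dilute HCl in methanol, where ring opening passes through a neutral para-quinone methide that the solvent traps reversibly, and this leads to 24.

**Step 17.** Bromide may open the oxolane or the dihydrobenzofurans at the O-benzylic carbons once these are complexed by boron; epimerisation or Friedel–Crafts reactions would follow. The fallback runs from 23 to 24 and replaces the Lewis acid by a nucleophile that attacks only the methyl groups: NaSEt in DMF at 140 °C, which cannot ionise the benzylic ethers. No new compound is involved.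

## Further compounds

F1 | step 14 | 3-(3,5-dimethoxyphenyl)-1-(4-methoxyphenyl)-2-{(2S,3S)-3-[(2R,3R)-3-(3,5-dimethoxyphenyl)-7-methoxy-2-(4-methoxyphenyl)-2,3-dihydro-1-benzofuran-5-yl]-6-methoxy-2-(4-methoxyphenyl)-2,3-dihydro-1-benzofuran-4-yl}prop-2-en-1-one (alkene geometry not defined) | COc1ccc([C@H]2Oc3cc(OC)cc(C(=Cc4cc(OC)cc(OC)c4)C(=O)c4ccc(OC)cc4)c3[C@@H]2c2cc(OC)c3c(c2)[C@@H](c2cc(OC)cc(OC)c2)[C@H](c2ccc(OC)cc2)O3)cc1
F2 | step 14 | [2-(3,5-dimethoxyphenyl)-3-(4-methoxyphenyl)-1-{(2S,3S)-3-[(2R,3R)-3-(3,5-dimethoxyphenyl)-7-methoxy-2-(4-methoxyphenyl)-2,3-dihydro-1-benzofuran-5-yl]-6-methoxy-2-(4-methoxyphenyl)-2,3-dihydro-1-benzofuran-4-yl}cyclopropyl](4-methoxyphenyl)methanone (cyclopropane configuration not defined) | COc1ccc([C@H]2Oc3cc(OC)cc(C4(C(=O)c5ccc(OC)cc5)C(c5cc(OC)cc(OC)c5)C4c4ccc(OC)cc4)c3[C@@H]2c2cc(OC)c3c(c2)[C@@H](c2cc(OC)cc(OC)c2)[C@H](c2ccc(OC)cc2)O3)cc1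
F3 | step 11 | 1,3-dioxo-1,3-dihydro-2H-isoindol-2-yl (2S,3S)-6-methoxy-2-(4-methoxyphenyl)-4-[(trifluoromethanesulfonyl)oxy]-2,3-dihydro-1-benzofuran-3-carboxylate | COc1ccc([C@H]2Oc3cc(OC)cc(OS(=O)(=O)C(F)(F)F)c3[C@@H]2C(=O)ON2C(=O)c3ccccc3C2=O)cc1
F4 | step 11 | [(2R,3R)-3-(3,5-dimethoxyphenyl)-7-methoxy-2-(4-methoxyphenyl)-2,3-dihydro-1-benzofuran-5-yl]lithium | [Li]c1cc(OC)c2c(c1)[C@@H](c1cc(OC)cc(OC)c1)[C@H](c1ccc(OC)cc1)O2
F5 | step 11 | [(2R,3R)-3-(3,5-dimethoxyphenyl)-7-methoxy-2-(4-methoxyphenyl)-2,3-dihydro-1-benzofuran-5-yl]zinc chloride | Cl[Zn]c1cc(OC)c2c(c1)[C@@H](c1cc(OC)cc(OC)c1)[C@H](c1ccc(OC)cc1)O2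
F6 | step 3 | (2S)-7-methoxy-2-(4-methoxyphenyl)-4-oxo-3-(trifluoroacetyl)-3,4-dihydro-2H-1-benzopyran-5-yl trifluoromethanesulfonate (C3 not defined) | O=C(C1[C@H](Oc2cc(OC)cc(OS(=O)(=O)C(F)(F)F)c2C1=O)c1ccc(OC)cc1)C(F)(F)F
F7 | step 3 | (2R)-3-diazo-7-methoxy-2-(4-methoxyphenyl)-4-oxo-3,4-dihydro-2H-1-benzopyran-5-yl trifluoromethanesulfonate | [N-]=[N+]=C1[C@H](Oc2cc(OC)cc(OS(=O)(=O)C(F)(F)F)c2C1=O)c1ccc(OC)cc1
F8 | step 3 | (2R)-6-methoxy-2-(4-methoxyphenyl)-3-(oxomethylidene)-2,3-dihydro-1-benzofuran-4-yl trifluoromethanesulfonate | COc1ccc([C@H]2Oc3cc(OC)cc(OS(=O)(=O)C(F)(F)F)c3C2=C=O)cc1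
F9 | step 3 | methyl (2S,3R)-6-methoxy-2-(4-methoxyphenyl)-4-[(trifluoromethanesulfonyl)oxy]-2,3-dihydro-1-benzofuran-3-carboxylate (2,3-cis) | COc1ccc([C@H]2Oc3cc(OC)cc(OS(=O)(=O)C(F)(F)F)c3[C@H]2C(=O)OC)cc1
F10 | step 15 | (2S,3R,4S)-3-(3,5-dimethoxyphenyl)-4-hydroxy-1,4-bis(4-methoxyphenyl)-2-{(2S,3S)-3-[(2R,3R)-3-(3,5-dimethoxyphenyl)-7-methoxy-2-(4-methoxyphenyl)-2,3-dihydro-1-benzofuran-5-yl]-6-methoxy-2-(4-methoxyphenyl)-2,3-dihydro-1-benzofuran-4-yl}butan-1-one | COc1ccc([C@H]2Oc3cc(OC)cc([C@@H](C(=O)c4ccc(OC)cc4)[C@H](c4cc(OC)cc(OC)c4)[C@@H](c4ccc(OC)cc4)O)c3[C@@H]2c2cc(OC)c3c(c2)[C@@H](c2cc(OC)cc(OC)c2)[C@H](c2ccc(OC)cc2)O3)cc1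
F11 | step 15 | (2S,3R,4S)-3-(3,5-dimethoxyphenyl)-1,4-bis(4-methoxyphenyl)-2-{(2S,3S)-3-[(2R,3R)-3-(3,5-dimethoxyphenyl)-7-methoxy-2-(4-methoxyphenyl)-2,3-dihydro-1-benzofuran-5-yl]-6-methoxy-2-(4-methoxyphenyl)-2,3-dihydro-1-benzofuran-4-yl}butane-1,4-diol (mixture at C1) | COc1ccc([C@H]2Oc3cc(OC)cc([C@@H](C(O)c4ccc(OC)cc4)[C@H](c4cc(OC)cc(OC)c4)[C@@H](c4ccc(OC)cc4)O)c3[C@@H]2c2cc(OC)c3c(c2)[C@@H](c2cc(OC)cc(OC)c2)[C@H](c2ccc(OC)cc2)O3)cc1
F12 | step 16 | (2S,3S)-3-[(2R,3R)-3-(3,5-dihydroxyphenyl)-7-hydroxy-2-(4-hydroxyphenyl)-2,3-dihydro-1-benzofuran-5-yl]-4-[(2S,3S,4R,5S)-4-(3,5-dihydroxyphenyl)-2,5-bis(4-hydroxyphenyl)oxolan-3-yl]-2-(4-hydroxyphenyl)-2,3-dihydro-1-benzofuran-6-ol | Oc1ccc([C@H]2Oc3cc(O)cc([C@@H]4[C@H](c5cc(O)cc(O)c5)[C@@H](c5ccc(O)cc5)O[C@@H]4c4ccc(O)cc4)c3[C@@H]2c2cc(O)c3c(c2)[C@@H](c2cc(O)cc(O)c2)[C@H](c2ccc(O)cc2)O3)cc1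
F0 | step 17 | none | none
A1 | alternative 1 | methyl 2-{2-[(2R,3R)-3-(3,5-dimethoxyphenyl)-7-methoxy-2-(4-methoxyphenyl)-2,3-dihydro-1-benzofuran-5-carbonyl]-3,5-dimethoxyphenyl}acetate | COC(=O)Cc1cc(OC)cc(OC)c1C(=O)c1cc(OC)c2c(c1)[C@@H](c1cc(OC)cc(OC)c1)[C@H](c1ccc(OC)cc1)O2
A2 | alternative 1 | methyl 3-[(2R,3R)-3-(3,5-dimethoxyphenyl)-7-methoxy-2-(4-methoxyphenyl)-2,3-dihydro-1-benzofuran-5-yl]-3-oxopropanoate | COC(=O)CC(=O)c1cc(OC)c2c(c1)[C@@H](c1cc(OC)cc(OC)c1)[C@H](c1ccc(OC)cc1)O2
A3 | alternative 1 | 3,5-dimethoxy-2-(trimethylsilyl)phenyl trifluoromethanesulfonate | COc1cc(OC)c([Si](C)(C)C)c(OS(=O)(=O)C(F)(F)F)c1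
A4 | alternative 2 | methyl (2S,3S)-6-methoxy-2-(4-methoxyphenyl)-4-[(trifluoromethanesulfonyl)oxy]-2,3-dihydro-1-benzofuran-3-carboxylate | COc1ccc([C@H]2Oc3cc(OC)cc(OS(=O)(=O)C(F)(F)F)c3[C@@H]2C(=O)OC)cc1
A5 | alternative 2 | (2S)-7-methoxy-2-(4-methoxyphenyl)-4-oxo-3,4-dihydro-2H-1-benzopyran-5-yl trifluoromethanesulfonate | C1[C@H](Oc2cc(OC)cc(OS(=O)(=O)C(F)(F)F)c2C1=O)c1ccc(OC)cc1
A6 | alternative 3 | (2S,3S)-3-[(2R,3R)-3-(3,5-dimethoxyphenyl)-7-methoxy-2-(4-methoxyphenyl)-2,3-dihydro-1-benzofuran-5-yl]-4-[(2R,3S,4R,5S)-4-(3,5-dimethoxyphenyl)-2,5-bis(4-methoxyphenyl)oxolan-3-yl]-6-methoxy-2-(4-methoxyphenyl)-2,3-dihydro-1-benzofuran | COc1ccc([C@H]2Oc3cc(OC)cc([C@@H]4[C@H](c5cc(OC)cc(OC)c5)[C@@H](c5ccc(OC)cc5)O[C@H]4c4ccc(OC)cc4)c3[C@@H]2c2cc(OC)c3c(c2)[C@@H](c2cc(OC)cc(OC)c2)[C@H](c2ccc(OC)cc2)O3)cc1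
A7 | alternative 3 | trans-2,3-bis(4-methoxyphenyl)oxirane (racemic, one enantiomer drawn) | COc1ccc([C@H]2O[C@@H]2c2ccc(OC)cc2)cc1
A8 | alternative 3 | (2S,3S)-3-[(2R,3R)-3-(3,5-dimethoxyphenyl)-7-methoxy-2-(4-methoxyphenyl)-2,3-dihydro-1-benzofuran-5-yl]-4-[(Z)-2-(3,5-dimethoxyphenyl)ethenyl]-6-methoxy-2-(4-methoxyphenyl)-2,3-dihydro-1-benzofuran | COc1ccc([C@H]2Oc3cc(OC)cc(/C=C\c4cc(OC)cc(OC)c4)c3[C@@H]2c2cc(OC)c3c(c2)[C@@H](c2cc(OC)cc(OC)c2)[C@H](c2ccc(OC)cc2)O3)cc1
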